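**Remarks on the chemistry**

- Check of the structures: no correction is needed. C3 is S in the 3‑formyl and 3‑methoxycarbonyl compounds and R in the 3‑hydroxymethyl and 3‑silyloxymethyl compounds for the same arrangement in space, because CHO and CO2Me outrank C2 and CH2OH does not. All of them are 2,3‑trans. The E enal corresponds to the E arylidene lactone (ring B anti to the carbonyl carbon, syn to ring A).
- Assumption: acid 1 and boronate 10 are taken as catalogue compounds. The sense of induction of a new catalytic step cannot be assigned in advance, so a calibration run settles the choice between the two pseudoenantiomers of the cinchona amine.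
- Tightening of the precursor design, with the disconnection unchanged:
  - Bromine is introduced before the lactone is closed, while the free phenol still directs para.
  - Only the ring‑locked E alkene is admitted, because E and Z enals would give opposite C2 configurations from the same bound conformer.
  - The lactol/enal pair is kept neutral and used promptly, with a weak acid co‑catalyst in a non‑polar solvent, because in acid the lactol can ionise to a benzofuran‑type allyl cation.
  - C5 stays a bromide through the cation‑prone stage, and the acid‑labile cinnamyl silyl ether is attached only afterwards.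

## Structural features

Hierochin B is a 2,3‑dihydrobenzofuran neolignan. Ring A (benzene) is fused through C3a and C7a to a dihydrofuran ring, whose C2 carries ring B, a 3,4‑dimethoxyphenyl group. Ring A bears a methoxy group at C7, next to the ring oxygen, and an (E)‑3‑hydroxyprop‑1‑enyl chain at C5, para to that oxygen; C3 carries a hydroxymethyl group. The only stereocentres are C2 (S) and C3 (R), which are adjacent and trans, the thermodynamically preferred arrangement for a 2‑aryl‑3‑alkyl dihydrobenzofuran. Three points are fragile: the O1–C2 bond, benzylic to a ring with a para methoxy group, ionises in acid; the electron‑rich cinnamyl alcohol is sensitive to acid and oxidants; and in any intermediate with a carbonyl group on C3 the O1–C2 bond opens under base by E1cB. The connectivity is easy to assemble. The real difficulty is absolute control at C2, which has no neighbouring group to direct it, whereas C3 can follow by equilibration while it carries a carbonyl group. The route uses the fact that O1–C2 lies beta to the exocyclic carbon on C3: at the aldehyde level, the dihydrofuran ring is the intramolecular oxa‑Michael adduct of the ring A phenol oxygen to a flat, achiral 2,3‑diarylpropenal, so the ring and both stereocentres can be made in one closure.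

## Logic of the disconnections

12 to 11: only the O–Si bond of the side‑chain oxygen is cut. The allylic alcohol is carried silylated because 10 is bought in that form. Nothing is simplified in the skeleton, and the forward step must be a neutral fluoride cleavage so that no acid meets the finished molecule.

11 to 9 and 10: the C5–C(alkenyl) bond is cut. This removes the acid‑ and oxidant‑sensitive propenyl chain from every earlier step and replaces it by a robust bromide, and the three‑carbon unit with its E geometry is bought. The forward step must couple an electron‑rich aryl bromide in the presence of a free primary alcohol with retention of alkene geometry.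

9 to 8: no skeletal bond is cut; the C3 carbon is raised to the aldehyde level. This makes O1–C2 beta to a carbonyl group and so opens the retro‑oxa‑Michael path. The forward reduction must be faster than epimerisation at C2 through ring opening of 8, so it is run in the same flask.

8 to 7: the O1–C2 bond is cut. One ring and both stereocentres disappear and a flat, achiral precursor remains, the largest simplification of the plan. The forward step must close a five‑membered ring in the 5‑endo mode, choose one face of C2, leave C3 trans, and be trapped before it reverses.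

7 to 6 to 5: 7 is the open tautomer of 6, and 6 is the half‑reduced form of 5; the cut behind them is the acyl C–O level of the lactone. The lactone fixes the alkene geometry in a ring and is the storable oxidation level. The forward reduction must stop at the lactol.

5 to 3 and 4: the exocyclic C=C bond at C3 is cut. Ring A and ring B fragments are joined convergently in one condensation. The forward step must give one alkene geometry and must not open the aryl lactone.

3 to 2 to 1: the lactone C–O bond and then the C5–Br bond are cut, leading to a single bought arylacetic acid. The forward order matters: bromination must come first, while the free phenol directs para.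

## Other disconnections considered

Alternative 1: The cut is the C5–C6 bond of ring A, and behind it the whole benzene ring is unravelled into carbonyl groups. The precursor is ethyl 3‑[(4R,5S)‑2‑acetyl‑4‑(tert‑butyldimethylsilyloxymethyl)‑5‑(3,4‑dimethoxyphenyl)‑2‑hydroxyoxolan‑3‑yl]‑2‑oxopropanoate A2, the lactol form of a 1,2‑diketone with an α‑keto ester arm. In the forward step the acetyl methyl group enolises and adds to the keto ester carbonyl; loss of two molecules of water and enolisation of the C7 carbonyl should give ethyl (2S,3R)‑3‑(tert‑butyldimethylsilyloxymethyl)‑2‑(3,4‑dimethoxyphenyl)‑7‑hydroxy‑2,3‑dihydrobenzofuran‑5‑carboxylate A1.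
- In favour: C2 and C3 are set on a saturated oxygen heterocycle before any arene exists, only a six‑membered closure is possible, and no intermediate has a C3 carbonyl that could trigger ring opening.
- Against: ring A of the target is an ordinary guaiacyl ring, so building it de novo spends bonds where there is no difficulty. A2 is long to assemble (α‑alkylation of a preformed enantiopure lactone core with a pyruvate unit, then acyl anion addition to the lactone carbonyl). A1 still needs O‑methylation and several steps to turn the ester into the propenol chain.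
- Comparison: on stereochemical security and on mechanistic precedent it is the better plan, since it needs no new asymmetric catalysis and no reversible stereo‑defining step. On regiochemical certainty in ring A it is the equal. On step economy it is clearly worse, at roughly twice the length.

Alternative 2: The cuts are C3a–C7a and C4–C5, a retro‑Diels–Alder with CO2 put back in. The precursor is 3‑{[(1S,2R)‑2‑(tert‑butyldimethylsilyloxymethyl)‑1‑(3,4‑dimethoxyphenyl)but‑3‑yn‑1‑yl]oxy}‑6‑(dimethoxymethyl)‑4‑methoxy‑2H‑pyran‑2‑one A4. On heating, the tethered alkyne should add across C3 and C6 of the pyranone, and loss of CO2 from the bridged adduct should give (2S,3R)‑3‑(tert‑butyldimethylsilyloxymethyl)‑5‑(dimethoxymethyl)‑2‑(3,4‑dimethoxyphenyl)‑7‑methoxy‑2,3‑dihydrobenzofuran A3.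
- In favour: two skeletal bonds and both rings form in one reagent‑free step, the tether fixes the regiochemistry, and the stereocentres are spectators.
- Against: the ether oxygen of A4 sits on a secondary carbon that is benzylic to a 4‑methoxyaryl ring, so making that C–O bond with defined configuration is difficult because substitution there tends to go through the cation. The same bond must survive the high temperature that an electron‑rich pyranone and an unactivated alkyne need. The acetal of A3 is still three to four steps from the propenol chain.
- Comparison: in bonds and rings formed per step it is the better plan (two bonds and two rings against one and one), and in not touching the stereocentres in the key step it is the better plan. It is the equal in regiocontrol. It is worse in where it places the stereochemical problem, which becomes a hard acyclic ether synthesis, and in step economy.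

Alternative 3: The cut is the C3–C3a bond. The precursor is the flavanone (S)‑6‑bromo‑2‑(3,4‑dimethoxyphenyl)‑8‑methoxychroman‑4‑one A6. PhI(OAc)2 in HC(OMe)3 with H2SO4 should iodinate the enol ether at C3; the ring A carbon then shifts from C4 to C3 with loss of PhI, and C4 leaves the ring as the ester, giving methyl (2S,3S)‑5‑bromo‑2‑(3,4‑dimethoxyphenyl)‑7‑methoxy‑2,3‑dihydrobenzofuran‑3‑carboxylate A5. Reduction of A5 would give 9 of the chosen route.
- In favour: the contraction is an established reaction type for flavanones and gives the trans ester. C2 is carried through unchanged. A6 is reached by known six‑membered conjugate‑addition chemistry. The bromide handle and the end game are the same as in the chosen plan.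
- Against: ring B, with two methoxy groups, is itself a good migrating group, so the competing shift of ring B from C2 to C3 (the isoflavone pathway) is favoured, while bromine makes ring A a poorer migrating group. The strongly acidic medium can open the pyranone ring at the 4‑methoxybenzylic C2–O bond and racemise C2.
- Comparison: in precedent for the key step it is the better plan. In step count and end game it is about the equal. It is worse in that the two substituents the target demands (electron‑rich ring B, halogenated ring A) both work against the desired migration, whereas in the chosen plan the electron‑rich ring B is what makes the closure possible.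

Key step: step 5

## Steps

Step 1
Reactants: 1 2‑(2‑hydroxy‑3‑methoxyphenyl)acetic acid
Product: 2 2‑(5‑bromo‑2‑hydroxy‑3‑methoxyphenyl)acetic acid
Conditions: NBS (1.0 equiv), MeCN, 0 °C to rt
Reagents that add atoms: N‑bromosuccinimide, O=C1CCC(=O)N1Br
Why: Electrophilic aromatic bromination; the free phenol is the strongest director and both its ortho positions are occupied, so bromine enters para to it (C5), which is why the halogen goes in before the phenol is tied up as the lactone.

Step 2
Reactants: 2 2‑(5‑bromo‑2‑hydroxy‑3‑methoxyphenyl)acetic acid
Product: 3 5‑bromo‑7‑methoxybenzofuran‑2(3H)‑one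
Conditions: p‑TsOH·H2O (5 mol %), toluene, reflux, Dean–Stark trap
Reagents that add atoms: none
Why: Acid‑catalysed lactonisation (intramolecular Fischer esterification) of a 2‑hydroxyarylacetic acid, driven by azeotropic removal of water; the aryl bromide and the methyl ether are inert.

Step 3
Reactants: 3 5‑bromo‑7‑methoxybenzofuran‑2(3H)‑one; 4 veratraldehyde (3,4‑dimethoxybenzaldehyde)
Product: 5 (E)‑5‑bromo‑3‑(3,4‑dimethoxybenzylidene)‑7‑methoxybenzofuran‑2(3H)‑one
Conditions: neutral Al2O3, CH2Cl2, rt, under N2
Reagents that add atoms: none
Why: Knoevenagel‑type condensation; C3 of the benzofuranone is strongly acidic (its enolate is a 2‑hydroxybenzofuran), adds to the aldehyde and loses water by E1cB, the non‑nucleophilic oxide surface spares the aryl lactone, and the E isomer (ring B anti to the lactone carbonyl) is the usual outcome for 3‑arylidene benzofuranones, so the alkene geometry needed later is fixed in a ring.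

Step 4
Reactants: 5 (E)‑5‑bromo‑3‑(3,4‑dimethoxybenzylidene)‑7‑methoxybenzofuran‑2(3H)‑one
Product: 6 (E)‑5‑bromo‑3‑(3,4‑dimethoxybenzylidene)‑7‑methoxy‑2,3‑dihydrobenzofuran‑2‑ol (lactol, racemic at C2, ring tautomer of enal 7)
Conditions: i‑Bu2AlH (1.1 equiv), CH2Cl2, −78 °C; aq. potassium sodium tartrate
Reagents that add atoms: none
Why: Partial reduction of a lactone to a lactol; at −78 °C the O‑aluminated hemiacetal should persist until the quench so that a second hydride is not delivered, the aryl bromide and the ring‑locked E alkene are untouched, and the neutral tartrate work‑up avoids acid, under which the lactol could ionise.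

Step 5
Reactants: 6 (E)‑5‑bromo‑3‑(3,4‑dimethoxybenzylidene)‑7‑methoxy‑2,3‑dihydrobenzofuran‑2‑ol
Product: 9 [(2S,3R)‑5‑bromo‑2‑(3,4‑dimethoxyphenyl)‑7‑methoxy‑2,3‑dihydrobenzofuran‑3‑yl]methanol, via enal 7 (not isolated), via trans aldehyde 8 (not isolated)
Conditions: 9‑amino‑9‑deoxy‑epi‑quinidine or 9‑amino‑9‑deoxy‑epi‑quinine (20 mol %; whichever pseudoenantiomer leads to the 2S series), PhCO2H (40 mol %), toluene, 0 °C; then MeOH, NaBH4 (1.5 equiv), −40 to 0 °C
Reagents that add atoms: none
Why: Proposed new method: lactol 6 opens to enal 7, which condenses with the primary amine to an iminium ion whose positive charge is shared by C2 through ring B (a 4‑methoxybenzylic cation, that is, a quinone‑methide‑like form); the ring A phenol, forced out of the alkene plane by the cis ring B and hydrogen‑bonded to the benzoate and quinuclidine of the catalyst, bonds to C2, the enamine is protonated at C3, the imine is hydrolysed to aldehyde 8, and NaBH4 reduces 8 in the same flask to 9. The closest known reaction type is the iminium‑catalysed asymmetric intramolecular oxa‑Michael addition of phenols to enals and enones, which closes six‑membered chroman and flavanone rings; a five‑membered closure onto an α‑aryl enal is new. The dihydrofuran ring closes in the 5‑endo‑trig mode, tolerable here because bond formation at the cation‑like C2 is early and because in the quinoid resonance form the same event is a 5‑exo attack on the exocyclic C2=C(aryl) bond. C2 is set by the catalyst: its two faces correspond to the two helical rotamers about the C3–C3a bond, and the chiral ion pair is expected to let only one of them close. C3 is set by the substrate, since the enamine and the α‑aryl aldehyde equilibrate to the trans isomer with aryl and formyl on opposite faces. The step needs face selectivity at C2, a single alkene geometry (secured by the lactone‑derived E alkene), 1,4‑ over 1,2‑addition (the 1,2‑adducts, lactol and N,O‑acetal, are reversible reservoirs) and kinetic trapping before retro‑Michael opening, which the cold hydride quench provides.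

Step 6
Reactants: 9 [(2S,3R)‑5‑bromo‑2‑(3,4‑dimethoxyphenyl)‑7‑methoxy‑2,3‑dihydrobenzofuran‑3‑yl]methanol; 10 (E)‑3‑(tert‑butyldimethylsilyloxy)prop‑1‑enylboronic acid pinacol ester
Product: 11 [(2S,3R)‑5‑[(E)‑3‑(tert‑butyldimethylsilyloxy)prop‑1‑enyl]‑2‑(3,4‑dimethoxyphenyl)‑7‑methoxy‑2,3‑dihydrobenzofuran‑3‑yl]methanol
Conditions: PdCl2(dppf) (5 mol %; dppf = 1,1'‑bis(diphenylphosphino)ferrocene), K2CO3 (3 equiv), 1,4‑dioxane/H2O 4:1, 85 °C
Reagents that add atoms: none
Why: Suzuki–Miyaura coupling; oxidative addition of the aryl bromide to zerovalent palladium, transmetalation of the base‑activated alkenylboronate and reductive elimination with retention of the E geometry, the free primary alcohol is tolerated, and with C3 at the alcohol level aqueous carbonate can no longer open the ring or epimerise C2 or C3.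

Step 7
Reactants: 11 [(2S,3R)‑5‑[(E)‑3‑(tert‑butyldimethylsilyloxy)prop‑1‑enyl]‑2‑(3,4‑dimethoxyphenyl)‑7‑methoxy‑2,3‑dihydrobenzofuran‑3‑yl]methanol
Product: 12 hierochin B, (E)‑3‑[(2S,3R)‑2‑(3,4‑dimethoxyphenyl)‑3‑(hydroxymethyl)‑7‑methoxy‑2,3‑dihydrobenzofuran‑5‑yl]prop‑2‑en‑1‑ol
Conditions: Bu4NF (1.2 equiv), THF, 0 °C to rt
Reagents that add atoms: none
Why: Fluoride cleavage of the primary allylic silyl ether through Si–F bond formation; the near‑neutral conditions spare the acid‑labile benzylic O1–C2 bond and the cinnamyl alcohol, and no stereocentre is touched.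

## Compound list

1 | 2‑(2‑hydroxy‑3‑methoxyphenyl)acetic acid | COc1cccc(CC(=O)O)c1O | starting material
2 | 2‑(5‑bromo‑2‑hydroxy‑3‑methoxyphenyl)acetic acid | COc1cc(Br)cc(CC(=O)O)c1O | intermediate
3 | 5‑bromo‑7‑methoxybenzofuran‑2(3H)‑one | COc1cc(Br)cc2CC(=O)Oc12 | intermediate
4 | veratraldehyde | COc1ccc(C=O)cc1OC | starting material
5 | (E)‑5‑bromo‑3‑(3,4‑dimethoxybenzylidene)‑7‑methoxybenzofuran‑2(3H)‑one | O=C1Oc2c(OC)cc(Br)cc2/C1=C\c3ccc(OC)c(OC)c3 | intermediate
6 | (E)‑5‑bromo‑3‑(3,4‑dimethoxybenzylidene)‑7‑methoxy‑2,3‑dihydrobenzofuran‑2‑ol (racemic lactol) | OC1Oc2c(OC)cc(Br)cc2/C1=C\c3ccc(OC)c(OC)c3 | intermediate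
7 | (E)‑2‑(5‑bromo‑2‑hydroxy‑3‑methoxyphenyl)‑3‑(3,4‑dimethoxyphenyl)prop‑2‑enal | O=C/C(c1cc(Br)cc(OC)c1O)=C/c1ccc(OC)c(OC)c1 | intermediate (not isolated)
8 | (2S,3S)‑5‑bromo‑2‑(3,4‑dimethoxyphenyl)‑7‑methoxy‑2,3‑dihydrobenzofuran‑3‑carbaldehyde (trans) | COc1ccc([C@H]2Oc3c(OC)cc(Br)cc3[C@@H]2C=O)cc1OC | intermediate (not isolated)
9 | [(2S,3R)‑5‑bromo‑2‑(3,4‑dimethoxyphenyl)‑7‑methoxy‑2,3‑dihydrobenzofuran‑3‑yl]methanol (trans) | COc1ccc([C@H]2Oc3c(OC)cc(Br)cc3[C@@H]2CO)cc1OC | intermediate
10 | (E)‑3‑(tert‑butyldimethylsilyloxy)prop‑1‑enylboronic acid pinacol ester | CC(C)(C)[Si](C)(C)OC/C=C/B1OC(C)(C)C(C)(C)O1 | starting material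
11 | [(2S,3R)‑5‑[(E)‑3‑(tert‑butyldimethylsilyloxy)prop‑1‑enyl]‑2‑(3,4‑dimethoxyphenyl)‑7‑methoxy‑2,3‑dihydrobenzofuran‑3‑yl]methanol | COc1ccc([C@H]2Oc3c(OC)cc(/C=C/CO[Si](C)(C)C(C)(C)C)cc3[C@@H]2CO)cc1OC | intermediate
12 | hierochin B | COc1ccc([C@H]2Oc3c(OC)cc(/C=C/CO)cc3[C@@H]2CO)cc1OC | target

## Step count and least certain steps

Total: 7 steps. Longest linear sequence: 7 steps (1 to 12); 4 and 10 enter as bought fragments.

**Step 5 (key step, new method).** Four processes can defeat it.
- Facial selection at C2 may be poor, because the transition state is loose and cation‑like, and because rotation about the C2–C3 bond of the iminium ion (through its benzylic cation form) would scramble the alkene geometry and feed the other enantiomer.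
- Retro‑Michael opening and re‑closure before the hydride quench would erode the enantiomeric purity.
- Ionisation of the lactol or of the N,O‑acetal to a benzofuran‑type allyl cation, followed by capture at the benzylic carbon, would drain material irreversibly into aromatic benzofurans.
- The ring‑closed aldehyde may not be favoured at equilibrium, in which case the quench would mainly reduce open enal; catalyst‑bound imine may also be reduced.

Fallback, known chemistry, from 2 back to 9: the closure is replaced by an enantioselective intramolecular carbenoid C–H insertion, an established route to 2‑aryl‑2,3‑dihydrobenzofuran‑3‑carboxylates. Fischer esterification of 2 (MeOH, H2SO4) should give methyl 2‑(5‑bromo‑2‑hydroxy‑3‑methoxyphenyl)acetate F1. O‑Alkylation with 3,4‑dimethoxybenzyl chloride (K2CO3, DMF) should give methyl 2‑[5‑bromo‑2‑(3,4‑dimethoxybenzyloxy)‑3‑methoxyphenyl]acetate F2. Diazo transfer (4‑acetamidobenzenesulfonyl azide, DBU, MeCN) should give methyl 2‑[5‑bromo‑2‑(3,4‑dimethoxybenzyloxy)‑3‑methoxyphenyl]‑2‑diazoacetate F3. Rh2(R‑PTTL)4, dirhodium tetrakis[N‑phthaloyl‑(R)‑tert‑leucinate], in toluene at low temperature should insert the carbenoid into the benzylic C–H bond to give the cis ester methyl (2S,3R)‑5‑bromo‑2‑(3,4‑dimethoxyphenyl)‑7‑methoxy‑2,3‑dihydrobenzofuran‑3‑carboxylate F4; the antipode of the catalyst is taken if the 2R series results. Brief treatment with NaOMe in MeOH at 0 °C should epimerise C3 to the trans ester methyl (2S,3S)‑5‑bromo‑2‑(3,4‑dimethoxyphenyl)‑7‑methoxy‑2,3‑dihydrobenzofuran‑3‑carboxylate F5. LiBH4 in THF then reduces the ester, and the route is rejoined at 9.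

**Step 4.** Over‑reduction is the main risk: collapse of the O‑aluminated hemiacetal of an aryl lactone releases the enal, which takes a second hydride. Allylic transposition of the lactol during work‑up or chromatography is the second.

Fallback, from 5 back to 7: exhaustive reduction of 5 (i‑Bu2AlH, 3 equiv, CH2Cl2, −78 to 0 °C) should give (E)‑2‑(5‑bromo‑2‑hydroxy‑3‑methoxyphenyl)‑3‑(3,4‑dimethoxyphenyl)prop‑2‑en‑1‑ol F6, a stable storage form. MnO2 in CH2Cl2, selective for the allylic alcohol, should then give 7, which enters step 5 directly in equilibrium with 6. The same oxidation would recycle open material recovered from step 5.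

**Step 3.** The aryl lactone may be opened by adventitious nucleophiles, the enolisable lactone may dimerise oxidatively, or an E/Z mixture may form.

Fallback, from 2 and 4 back to 5: a Perkin condensation (Ac2O, Et3N, 100 °C), in which the mixed anhydride of the acid is the enolising species and the lactone closes in the same pot. Isolated 3 is bypassed and no compound outside the list is made (F0).

**Step 6.** Oxidative addition into the electron‑rich aryl bromide may be slow, the alkenylboronate may protodeboronate, and the silyl ether may be partly lost in hot aqueous base.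

Fallback, from 9 back to 12: a Mizoroki–Heck reaction with methyl acrylate (Pd(OAc)2, P(o‑tol)3, K2CO3, DMF, 100 °C) should give methyl (E)‑3‑[(2S,3R)‑2‑(3,4‑dimethoxyphenyl)‑3‑(hydroxymethyl)‑7‑methoxy‑2,3‑dihydrobenzofuran‑5‑yl]prop‑2‑enoate F7. Reduction with i‑Bu2AlH (excess, CH2Cl2, −78 °C) gives the allylic alcohol, so the route is rejoined at 12 without 11.

## Further compounds

F1 | step 5 | methyl 2‑(5‑bromo‑2‑hydroxy‑3‑methoxyphenyl)acetate | COC(=O)Cc1cc(Br)cc(OC)c1O
F2 | step 5 | methyl 2‑[5‑bromo‑2‑(3,4‑dimethoxybenzyloxy)‑3‑methoxyphenyl]acetate | COC(=O)Cc1cc(Br)cc(OC)c1OCc1ccc(OC)c(OC)c1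
F3 | step 5 | methyl 2‑[5‑bromo‑2‑(3,4‑dimethoxybenzyloxy)‑3‑methoxyphenyl]‑2‑diazoacetate | COC(=O)C(=[N+]=[N-])c1cc(Br)cc(OC)c1OCc1ccc(OC)c(OC)c1
F4 | step 5 | methyl (2S,3R)‑5‑bromo‑2‑(3,4‑dimethoxyphenyl)‑7‑methoxy‑2,3‑dihydrobenzofuran‑3‑carboxylate (cis) | COc1ccc([C@H]2Oc3c(OC)cc(Br)cc3[C@H]2C(=O)OC)cc1OC
F5 | step 5 | methyl (2S,3S)‑5‑bromo‑2‑(3,4‑dimethoxyphenyl)‑7‑methoxy‑2,3‑dihydrobenzofuran‑3‑carboxylate (trans) | COc1ccc([C@H]2Oc3c(OC)cc(Br)cc3[C@@H]2C(=O)OC)cc1OC
F6 | step 4 | (E)‑2‑(5‑bromo‑2‑hydroxy‑3‑methoxyphenyl)‑3‑(3,4‑dimethoxyphenyl)prop‑2‑en‑1‑ol | OC/C(c1cc(Br)cc(OC)c1O)=C/c1ccc(OC)c(OC)c1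
F0 | step 3 | none | none
F7 | step 6 | methyl (E)‑3‑[(2S,3R)‑2‑(3,4‑dimethoxyphenyl)‑3‑(hydroxymethyl)‑7‑methoxy‑2,3‑dihydrobenzofuran‑5‑yl]prop‑2‑enoate | COc1ccc([C@H]2Oc3c(OC)cc(/C=C/C(=O)OC)cc3[C@@H]2CO)cc1OC
A1 | alternative 1 | ethyl (2S,3R)‑3‑(tert‑butyldimethylsilyloxymethyl)‑2‑(3,4‑dimethoxyphenyl)‑7‑hydroxy‑2,3‑dihydrobenzofuran‑5‑carboxylate | COc1ccc([C@H]2Oc3c(O)cc(C(=O)OCC)cc3[C@@H]2CO[Si](C)(C)C(C)(C)C)cc1OC
A2 | alternative 1 | ethyl 3‑[(4R,5S)‑2‑acetyl‑4‑(tert‑butyldimethylsilyloxymethyl)‑5‑(3,4‑dimethoxyphenyl)‑2‑hydroxyoxolan‑3‑yl]‑2‑oxopropanoate (C2 and C3 of the oxolane unassigned) | COc1ccc([C@H]2OC(O)(C(C)=O)C(CC(=O)C(=O)OCC)[C@@H]2CO[Si](C)(C)C(C)(C)C)cc1OC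
A3 | alternative 2 | (2S,3R)‑3‑(tert‑butyldimethylsilyloxymethyl)‑5‑(dimethoxymethyl)‑2‑(3,4‑dimethoxyphenyl)‑7‑methoxy‑2,3‑dihydrobenzofuran | COc1ccc([C@H]2Oc3c(OC)cc(C(OC)OC)cc3[C@@H]2CO[Si](C)(C)C(C)(C)C)cc1OC
A4 | alternative 2 | 3‑{[(1S,2R)‑2‑(tert‑butyldimethylsilyloxymethyl)‑1‑(3,4‑dimethoxyphenyl)but‑3‑yn‑1‑yl]oxy}‑6‑(dimethoxymethyl)‑4‑methoxy‑2H‑pyran‑2‑one | COc1ccc([C@@H](OC2=C(OC)C=C(C(OC)OC)OC2=O)[C@@H](CO[Si](C)(C)C(C)(C)C)C#C)cc1OC
A5 | alternative 3 | methyl (2S,3S)‑5‑bromo‑2‑(3,4‑dimethoxyphenyl)‑7‑methoxy‑2,3‑dihydrobenzofuran‑3‑carboxylate (trans) | COc1ccc([C@H]2Oc3c(OC)cc(Br)cc3[C@@H]2C(=O)OC)cc1OC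
A6 | alternative 3 | (S)‑6‑bromo‑2‑(3,4‑dimethoxyphenyl)‑8‑methoxychroman‑4‑one | COc1ccc([C@@H]2CC(=O)c3cc(Br)cc(OC)c3O2)cc1OC
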